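**Assumption:** colpol is achiral, so "single enantiomer" does not apply. The only stereo-element is the Z-alkene, which is set in Step 8. I assume 4-methoxyphenol, allyl bromide and 2-bromoresorcinol are commercially available. Compound numbers start at Step 1.

## Retrosynthetic overview
- Colpol is a Z-1,4-diarylbut-2-ene. Disconnect the C=C by Z-selective cross-metathesis of two allylarenes, with a final global removal of the phenol protecting groups.
- The 2-hydroxy-4-bromo-5-methoxyphenyl half comes from 4-methoxyphenol by O-allylation, Claisen rearrangement, acetylation, and OMe-directed bromination.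
- The 4-bromo-3,5-dihydroxyphenyl half comes from 2-bromoresorcinol by bis-silylation, sterically controlled Ir C–H borylation at C5, and Suzuki allylation.
- No rings are formed; both aromatic rings are present in the starting materials.

## Route

**Step 1**
Reactants: 1 (4-methoxyphenol); 2 (allyl bromide)
Product: 3 (1-allyloxy-4-methoxybenzene)
Conditions: K2CO3, acetone, reflux
Reagents that add atoms: allyl bromide, C=CCBr
Why: Williamson ether synthesis of the phenoxide.

**Step 2**
Reactants: 3
Product: 4 (2-allyl-4-methoxyphenol)
Conditions: neat or o-dichlorobenzene, 190–200 °C (sealed tube or microwave)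
Reagents that add atoms: none
Why: Aromatic Claisen [3,3] rearrangement. The para position is blocked by OMe, so the allyl group goes ortho to OH, with no stereocentre formed.

**Step 3**
Reactants: 4; 5 (acetic anhydride)
Product: 6 (2-allyl-4-methoxyphenyl acetate)
Conditions: Ac2O, Et3N, DMAP (cat.), CH2Cl2, 0 °C to rt
Reagents that add atoms: Ac2O, CC(=O)OC(C)=O
Why: Acetylation turns the strongly directing OH into a weakly donating OAc. This lets OMe control the next bromination, and the acetate is also a protecting group.

**Step 4**
Reactants: 6; 7 (N-bromosuccinimide)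
Product: 8 (2-allyl-5-bromo-4-methoxyphenyl acetate)
Conditions: NBS, MeCN, 0 °C to rt, dark
Reagents that add atoms: NBS, O=C1CCC(=O)N1Br
Why: Electrophilic aromatic bromination goes ortho to OMe and para to the allyl group. This is the most activated and least hindered site, and it gives the Br/OMe/chain pattern of the target. NBS without light or radical initiator leaves the terminal alkene untouched.

**Step 5**
Reactants: 9 (2-bromoresorcinol); 10 (TBSCl)
Product: 11 (2-bromo-1,3-bis(tert-butyldimethylsilyloxy)benzene)
Conditions: TBSCl (2.5 equiv), imidazole, DMF, rt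
Reagents that add atoms: TBSCl, CC(C)(C)[Si](C)(C)Cl
Why: Silylation of the phenols gives base-stable protection. The bulky OTBS groups also direct the next step to C5.

**Step 6**
Reactants: 11; 12 (bis(pinacolato)diboron)
Product: 13 (2-[4-bromo-3,5-bis(TBSO)phenyl]-4,4,5,5-tetramethyl-1,3,2-dioxaborolane)
Conditions: B2pin2, [Ir(OMe)(cod)]2 (1.5 mol%), dtbpy (3 mol%), THF, 80 °C
Reagents that add atoms: B2pin2, CC1(C)OB(OC1(C)C)B2OC(C)(C)C(C)(C)O2
Why: Ir-catalysed C–H borylation is sterically controlled. It occurs only at C5, which has no ortho substituents, and leaves the C–Br bond intact.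

**Step 7**
Reactants: 13; 2 (allyl bromide)
Product: 14 (5-allyl-2-bromo-1,3-bis(TBSO)benzene)
Conditions: Pd(PPh3)4 (5 mol%), K3PO4, THF/H2O, 60 °C
Reagents that add atoms: allyl bromide, C=CCBr
Why: Suzuki–Miyaura allylation. Allyl bromide undergoes oxidative addition far faster than the Ar–Br flanked by two OTBS groups, so the aryl bromide survives.

**Step 8**
Reactants: 8 (1 equiv); 14 (2.5 equiv)
Product: 15 ((Z)-1-(2-acetoxy-4-bromo-5-methoxyphenyl)-4-[4-bromo-3,5-bis(TBSO)phenyl]but-2-ene)
Conditions: Z-selective cyclometalated Ru metathesis catalyst (5 mol%), THF, 35 °C, under N2 with partial vacuum to remove ethylene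
Reagents that add atoms: none
Why: Z-selective cross-metathesis of two terminal allylarenes sets the cis C=C kinetically through a side-on metallacyclobutane. Excess 14 suppresses homodimerisation of 8, and the Z-homodimer of 14 is removed by chromatography.

**Step 9**
Reactants: 15
Product: 16 (colpol)
Conditions: TBAF (5 equiv), THF, 0 °C to rt, 2 h; then aq. NH4Cl
Reagents that add atoms: none
Why: Fluoride removes both aryl TBS ethers and cleaves the aryl acetate. The Z-alkene, the aryl bromides and the OMe group are unaffected, and no stereocentre is touched.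

## Compound list
1 | 4-methoxyphenol | COc1ccc(O)cc1 | starting material
2 | allyl bromide | C=CCBr | starting material
3 | 1-allyloxy-4-methoxybenzene | C=CCOc1ccc(OC)cc1 | intermediate
4 | 2-allyl-4-methoxyphenol | C=CCc1cc(OC)ccc1O | intermediate
5 | acetic anhydride | CC(=O)OC(C)=O | reagent
6 | 2-allyl-4-methoxyphenyl acetate | C=CCc1cc(OC)ccc1OC(C)=O | intermediate
7 | N-bromosuccinimide | O=C1CCC(=O)N1Br | reagent
8 | 2-allyl-5-bromo-4-methoxyphenyl acetate | C=CCc1cc(OC)c(Br)cc1OC(C)=O | intermediate
9 | 2-bromoresorcinol | Oc1cccc(O)c1Br | starting material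
10 | tert-butyldimethylsilyl chloride | CC(C)(C)[Si](C)(C)Cl | reagent
11 | 2-bromo-1,3-bis(TBSO)benzene | CC(C)(C)[Si](C)(C)Oc1cccc(O[Si](C)(C)C(C)(C)C)c1Br | intermediate
12 | bis(pinacolato)diboron | CC1(C)OB(OC1(C)C)B2OC(C)(C)C(C)(C)O2 | reagent
13 | 4-bromo-3,5-bis(TBSO)phenyl-Bpin | CC1(C)OB(OC1(C)C)c1cc(O[Si](C)(C)C(C)(C)C)c(Br)c(O[Si](C)(C)C(C)(C)C)c1 | intermediate
14 | 5-allyl-2-bromo-1,3-bis(TBSO)benzene | C=CCc1cc(O[Si](C)(C)C(C)(C)C)c(Br)c(O[Si](C)(C)C(C)(C)C)c1 | intermediate
15 | protected Z-diarylbutene | CC(=O)Oc1cc(Br)c(OC)cc1C/C=C\Cc1cc(O[Si](C)(C)C(C)(C)C)c(Br)c(O[Si](C)(C)C(C)(C)C)c1 | intermediate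
16 | colpol | COc1cc(C/C=C\Cc2cc(O)c(Br)c(O)c2)c(O)cc1Br | target

## Totals
- Total steps: 9.
- Longest linear sequence: 6 steps (1, 2, 3, 4, 8, 9).

## Steps most likely to fail, with fallbacks
1. **Step 8 (cross-metathesis).** Risks are a statistical product mixture, incomplete Z-selectivity, and a chelating ortho-OAc.
   - Fallback: a Z-selective Wittig olefination. Ozonolysis of 8 gives the arylacetaldehyde. Ozonolysis and NaBH4 reduction of 14 give Ar–CH2CH2OH, which is converted with PPh3·HBr into the phosphonium salt. Salt-free ylide formation (NaHMDS) and coupling then give the Z-olefin, followed by Step 9.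
2. **Step 4 (regioselective bromination).** The competing sites are C3 and C6, and the allyl alkene could react.
   - Fallback: install Br before the carbon chain. Dakin oxidation of 3-bromo-4-methoxybenzaldehyde gives 3-bromo-4-methoxyphenol. Casnati–Skattebøl ortho-formylation (MgCl2, Et3N, paraformaldehyde) then gives 4-bromo-2-hydroxy-5-methoxybenzaldehyde. Reduce and protect to the benzyl alcohol, convert to the benzyl bromide, and couple with vinylMgBr/CuI to reach an equivalent allylarene.
3. **Step 7 (Suzuki allylation of an Ar–Br/Ar–Bpin "AB" monomer).** Oligomerisation or protodeboronation could compete.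
   - Fallback: start from 4-bromo-3,5-dihydroxybenzoic acid. Protect the phenols as TBS ethers and reduce the acid to the benzyl alcohol. Convert this to the benzyl bromide and couple with vinylMgBr/CuI to give 14 without any boron intermediate.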